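A racemate whose Za is the quicker form cannot lift the share of Zg above its value at the first instant, when Za and Zb stand equal, since Za can afterwards only lag behind Zb.

| setting | teal | red | theta | epsilon | eta | beta |
|---|---|---|---|---|---|---|
| Za | 41 mM | 41 mM | 41 mM | 41 mM | 41 mM | 41 mM |
| Zb | 41 mM | 41 mM | 41 mM | 41 mM | 41 mM | 41 mM |
| Zc | 1.7 equiv | 3.8 equiv | 2.50 equiv | 2.50 equiv | 2.50 equiv | 2.50 equiv |
| Zd | 0.77 mol% | 0.77 mol% | 0.77 mol% | 0.77 mol% | 0.77 mol% | 0.77 mol% |
| Ze | 4.5 mol% | 4.5 mol% | 4.5 mol% | 4.5 mol% | 4.5 mol% | 4.5 mol% |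
| temperature | −2 °C | 47 °C | 5 °C | 65 °C | 35 °C | −25 °C |
| remark | run made earlier | run made earlier |  |  |  |  |
| time |  |  | 30 min | 30 min | 30 min | 30 min |

| run | time / min | Zg / % | Zh / % | Za / % |
|---|---|---|---|---|
| teal | 3.00 | 2 | 0 | 47 |
| teal | 6.00 | 4 | 2 | 47 |
| teal | 10.0 | 5 | 3 | 45 |
| teal | 12.0 | 8 | 1 | 42 |
| teal | 15.0 | 8 | 2 | 44 |
| teal | 20.0 | 9 | 3 | 41 |
| red | 0.167 | 3 | 4 | 45 |
| red | 0.333 | 10 | 2 | 44 |
| red | 0.500 | 12 | 6 | 38 |
| red | 0.833 | 17 | 8 | 36 |
| red | 1.33 | 25 | 10 | 33 |
| red | 2.50 | 31 | 14 | 20 |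

(each reading ± 1.5 percentage points)

- Zd is single-handed; Za and Zb are mirror images of each other, charged as a racemate, each of them at the stated concentration
- steps thought possible: Zc + Zd + Za -> Zd + Zg; Zc + Zd + Zb -> Zd + Zh; Za + Ze <-> Zb + Ze; 2 Zc -> Zf

* which flask leads in share of Zg in all that became Zg or Zh ("all alike" within 1.5 percentage points) (theta / epsilon / eta / beta / all alike)
* share of Zg in all that became Zg or Zh, theta
* share of Zg in all that became Zg or Zh, epsilon
* share of Zg in all that became Zg or Zh, eta
* share of Zg in all that became Zg or Zh, beta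

Let a and b be the fractions left of the Za and of the Zb charged. With no crossing between the forms, both decay under the same Zc and Zd, so the selectivity factor s is ln a over ln b. The teal run at 20.0 min reads a = 82.0% and b = 94.0%, so s reads 3.21. The red run at 2.50 min reads a = 40.0% and b = 72.0%, so s reads 2.79, lower in the hotter run. These readings give 76.2% from teal and 73.6% from red for the ceiling share, s divided by s plus one.

Next comes epsilon. Za decays in the red run at 0.367 min⁻¹. Scaled to the charged Zc of epsilon, with no allowance for its higher temperature, and held for 30 min, that leaves a = 0.0722%, and through s it leaves b = 7.48%. Plain resolution with Zc held at its charge therefore gives 51.9%. The weak link is the pair a and b, reckoned as if Zc were never used up and no Zb ever became Za. Ze can carry the slower Zb into Za, and where it holds a equal to b the share stays at the ceiling for that temperature. My own reckoning therefore expects epsilon above 51.9% and below 73.6%, which was read at 47 °C, and beta, colder than teal, at about 76.2% or above, in the lead.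

The forecast names beta, with 73% for theta, 56% for epsilon, 62% for eta and 79% for beta, on the ground that “Racemisation by Ze is not visibly competitive, even at 47 °C, though the data cannot exclude it at 65 °C.”

The flasks give 73.9% for theta, 69.9% for epsilon, 71.4% for eta and 80.1% for beta, and beta leads.

    Zc + Zd + Za → Zd + Zg (k = 98.0 M⁻² s⁻¹, Ea = 41.0 kJ mol⁻¹)
    Zc + Zd + Zb → Zd + Zh (k = 34.0 M⁻² s⁻¹, Ea = 45.0 kJ mol⁻¹)
    Za + Ze ⇌ Zb + Ze, rate k3*[Ze]*[Za] forward; the back reaction follows from the equilibrium constant (k = 1.50 M⁻¹ s⁻¹, Ea = 54.0 kJ mol⁻¹)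
    2 Zc → Zf (k = 0.00360 M⁻¹ s⁻¹, Ea = 53.0 kJ mol⁻¹)
    (constants at 35 °C)

Epsilon stands 14 percentage points above the forecast. It ends with 16% of its Za and 16% of its Zb left, equal fractions. The ratio of the two paths at the start of epsilon, 2.5, puts the ceiling at 65 °C at 71.5%, lower than the 73.6% read in red, and the share of epsilon lies 1.6 points under it. A neighbour of epsilon is charged with 0.620 equiv of Zc, and the same reckoning applies. It ends with Zc at 0%, and with 71% of its Za and 71% of its Zb left, so a equals b again, and its ceiling stands at 71.5%. That flask gives 71.1%.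

All runs are simulated from invented constants; scatter was added.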